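The dihydropyran ring is opened at the bond between the benzylic methylene C4 and arene carbon C4a. The plan exploits two features. C3–C4 is an unsubstituted two-carbon bridge on the quaternary ether carbon C2, hence a masked vinyl group. C4a lies between the oxygen-bearing carbons C5 and C8a of the benzene ring, where iodine is easily placed. The precursor is an acyclic, enantioenriched tertiary allyl aryl ether made from methyl 3-iodoorsellinate and isoprene monoepoxide. One-pot hydroboration and intramolecular B-alkyl Suzuki–Miyaura coupling closes the chroman at the final oxidation level without touching C2. Prenyl group, diene and free acid follow, without protecting groups.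

Key step: step 3

Assumption: the (S,S) enantiomer of the ligand in step 2 is taken to deliver the R ether 4. Should the sense of induction be the opposite, the equally available (R,R) ligand is used and nothing else changes.

Step 1
Reactants: 1 methyl orsellinate (methyl 2,4-dihydroxy-6-methylbenzoate)
Product: 2 methyl 2,4-dihydroxy-3-iodo-6-methylbenzoate
Conditions: I2 (1.0 equiv), NaHCO3, THF–H2O, 0 °C to rt
Reagents that add atoms: iodine, II
Why: Electrophilic aromatic iodination of the 4-phenoxide, under the weakly basic aqueous conditions that convert resorcinol into 2-iodoresorcinol, should put the bulky halogen on C3, flanked only by two oxygen atoms, in preference to C5, which is shielded by the 6-methyl group, and one equivalent of iodine limits double iodination.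

Step 2
Reactants: 2 methyl 2,4-dihydroxy-3-iodo-6-methylbenzoate; 3 racemic 2-methyl-2-vinyloxirane (isoprene monoepoxide)
Product: 4 methyl 2-hydroxy-4-{[(2R)-1-hydroxy-2-methylbut-3-en-2-yl]oxy}-3-iodo-6-methylbenzoate
Conditions: Pd2(dba)3·CHCl3 (1 mol %), (1S,2S)-N,N'-bis[2-(diphenylphosphino)benzoyl]cyclohexane-1,2-diamine (DACH-phenyl ligand, 3 mol %), CH2Cl2, rt
Reagents that add atoms: none
Why: In this asymmetric Tsuji–Trost allylic etherification, run as a dynamic kinetic asymmetric transformation, the racemic vinyl epoxide ionises to interconverting π-allylpalladium alkoxides, the acidic unchelated 4-OH protonates the alkoxide and is delivered, hydrogen-bonded to the new hydroxyl group, to the tertiary allyl terminus inside the chiral pocket, which sets C2 as R, while the chelated 2-OH and the hindered C–I bond stay untouched at room temperature.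

Step 3
Reactants: 4 methyl 2-hydroxy-4-{[(2R)-1-hydroxy-2-methylbut-3-en-2-yl]oxy}-3-iodo-6-methylbenzoate
Product: 6 methyl (2R)-5-hydroxy-2-(hydroxymethyl)-2,7-dimethyl-3,4-dihydro-2H-chromene-6-carboxylate, via B-alkyl-9-BBN borane 5 (not isolated)
Conditions: 9-BBN-H (0.5 M in THF, 3 equiv), 0 °C to rt; H2O quench; then PdCl2(dppf)·CH2Cl2 (5 mol %), aq. K3PO4 (3 M), THF–DMF, 0.01 M, 50 °C
Reagents that add atoms: 9-borabicyclo[3.3.1]nonane (9-BBN-H), [H]B1C2CCCC1CCC2 (boron cages held in 5; only hydrogen stays in 6)
Why: 9-BBN first ties up the primary hydroxyl group as its borinate and then adds anti-Markovnikov to the monosubstituted vinyl group, the bulk of the reagent and of the neighbouring quaternary C2 placing boron only on the terminal carbon, the future C4. Zerovalent palladium then inserts into the single C–I bond at the future C4a, the base-activated B-alkyl group is transferred intramolecularly, and reductive elimination from the seven-membered palladacycle forges C4–C4a; the closest known reaction type is the one-pot hydroboration and intramolecular B-alkyl Suzuki–Miyaura coupling used for benzo-fused five- and six-membered rings. The dihydropyran ring is thus closed in what amounts to a 6-endo, anti-Markovnikov hydroarylation of the vinyl group, a mode that a Heck closure (5-exo) or a cationic closure (Markovnikov) of the same ether would not give. No stereocentre is made: none of the four bonds at C2 is touched and the medium is never acidic, so the R configuration from step 2 is carried over, and the allylic ether, which could ionise on palladium or undergo a Claisen shift, is already saturated before the metal is added. The regiochemistry on the arene is fixed by the iodine between the two oxygen-bearing carbons, so closure onto the other ortho carbon (future C8) is impossible, and the wide bite angle of dppf favours reductive elimination over β-hydride loss from C3.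

Step 4
Reactants: 6 methyl (2R)-5-hydroxy-2-(hydroxymethyl)-2,7-dimethyl-3,4-dihydro-2H-chromene-6-carboxylate
Product: 7 methyl (2R)-5-hydroxy-2-(hydroxymethyl)-8-iodo-2,7-dimethyl-3,4-dihydro-2H-chromene-6-carboxylate
Conditions: NIS (1.05 equiv), MeCN, 0 °C, dark
Reagents that add atoms: N-iodosuccinimide, O=C1CCC(=O)N1I
Why: Electrophilic aromatic iodination can only strike C8, the single unsubstituted ring carbon, which is para to the C5 hydroxyl and ortho to the ring oxygen, and polar conditions in the dark leave the benzylic positions and the primary alcohol alone.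

Step 5
Reactants: 7 methyl (2R)-5-hydroxy-2-(hydroxymethyl)-8-iodo-2,7-dimethyl-3,4-dihydro-2H-chromene-6-carboxylate
Product: 8 methyl (2R)-5-hydroxy-2-(hydroxymethyl)-2,7-dimethyl-8-(3-methylbut-2-en-1-yl)-3,4-dihydro-2H-chromene-6-carboxylate
Conditions: tributyl(3-methylbut-2-enyl)stannane (1.5 equiv), Pd2(dba)3·CHCl3 (2.5 mol %), AsPh3 (20 mol %), DMF, 60 °C
Reagents that add atoms: tributyl(3-methylbut-2-enyl)stannane, CC(C)=CC[Sn](CCCC)(CCCC)CCCC
Why: In this Stille coupling, oxidative addition of zerovalent palladium into the C8–I bond, transmetalation accelerated by the weakly bound arsine, and reductive elimination at the unsubstituted terminus of the dimethylallyl ligand, the only one that fits between the two ortho substituents, should give the linear prenyl group under neutral conditions that tolerate the free phenol, the alcohol and the ester.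

Step 6
Reactants: 8 methyl (2R)-5-hydroxy-2-(hydroxymethyl)-2,7-dimethyl-8-(3-methylbut-2-en-1-yl)-3,4-dihydro-2H-chromene-6-carboxylate
Product: 9 methyl (2R)-2-formyl-5-hydroxy-2,7-dimethyl-8-(3-methylbut-2-en-1-yl)-3,4-dihydro-2H-chromene-6-carboxylate
Conditions: Dess–Martin periodinane (1.2 equiv), CH2Cl2, 0 °C to rt
Reagents that add atoms: none
Why: Dess–Martin oxidation stops at the aldehyde, which has no α-hydrogen so that C2 cannot epimerise, and it leaves the trisubstituted alkene and the fully substituted, chelated phenol untouched.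

Step 7
Reactants: 9 methyl (2R)-2-formyl-5-hydroxy-2,7-dimethyl-8-(3-methylbut-2-en-1-yl)-3,4-dihydro-2H-chromene-6-carboxylate
Product: 10 methyl (2R)-5-hydroxy-2,7-dimethyl-2-[(1E)-4-methylpenta-1,3-dien-1-yl]-8-(3-methylbut-2-en-1-yl)-3,4-dihydro-2H-chromene-6-carboxylate
Conditions: prenyl bromide (2.5 equiv), PBu3 (2.5 equiv), THF, rt; KOt-Bu (2.5 equiv), −78 °C; then 9, −78 °C to rt
Reagents that add atoms: 1-bromo-3-methylbut-2-ene (prenyl bromide), CC(C)=CCBr
Why: Wittig olefination with a semi-stabilised allylic ylide carried on a trialkylphosphine, a combination known to favour E-alkenes, should set the new C1'=C2' double bond as E on this chroman-2-carbaldehyde, the trisubstituted end of the diene carries no geometry, and the excess ylide absorbs the phenol proton without attacking the hindered ester.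

Step 8
Reactants: 10 methyl (2R)-5-hydroxy-2,7-dimethyl-2-[(1E)-4-methylpenta-1,3-dien-1-yl]-8-(3-methylbut-2-en-1-yl)-3,4-dihydro-2H-chromene-6-carboxylate
Product: 11 (2R)-5-hydroxy-2,7-dimethyl-2-[(1E)-4-methylpenta-1,3-dien-1-yl]-8-(3-methylbut-2-en-1-yl)-3,4-dihydro-2H-chromene-6-carboxylic acid
Conditions: NaOH (5 M aq., excess), DMSO, 80 °C; then 1 M HCl to pH 3, 0 °C
Reagents that add atoms: sodium hydroxide, [Na+].[OH-]
Why: Saponification of the doubly ortho-substituted, chelated methyl salicylate needs hot hydroxide in a dipolar aprotic medium, which the ether, the diene and the prenyl group tolerate, and cold, mild acidification avoids decarboxylation of the orsellinic-type acid, with C2 not involved.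

Compound list
1 | methyl orsellinate (methyl 2,4-dihydroxy-6-methylbenzoate) | COC(=O)c1c(C)cc(O)cc1O | starting material
2 | methyl 2,4-dihydroxy-3-iodo-6-methylbenzoate | COC(=O)c1c(C)cc(O)c(I)c1O | intermediate
3 | 2-methyl-2-vinyloxirane (isoprene monoepoxide, racemic) | CC1(C=C)CO1 | starting material
4 | methyl 2-hydroxy-4-{[(2R)-1-hydroxy-2-methylbut-3-en-2-yl]oxy}-3-iodo-6-methylbenzoate | OC[C@@](Oc1cc(C)c(C(=O)OC)c(O)c1I)(C)C=C | intermediate
5 | methyl 4-{[(2R)-4-(9-borabicyclo[3.3.1]nonan-9-yl)-1-(9-borabicyclo[3.3.1]nonan-9-yloxy)-2-methylbutan-2-yl]oxy}-2-hydroxy-3-iodo-6-methylbenzoate | O(B1C2CCCC1CCC2)C[C@@](Oc1cc(C)c(C(=O)OC)c(O)c1I)(C)CCB1C2CCCC1CCC2 | intermediate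
6 | methyl (2R)-5-hydroxy-2-(hydroxymethyl)-2,7-dimethyl-3,4-dihydro-2H-chromene-6-carboxylate | OC[C@@]1(C)CCc2c(O)c(C(=O)OC)c(C)cc2O1 | intermediate
7 | methyl (2R)-5-hydroxy-2-(hydroxymethyl)-8-iodo-2,7-dimethyl-3,4-dihydro-2H-chromene-6-carboxylate | OC[C@@]1(C)CCc2c(O)c(C(=O)OC)c(C)c(I)c2O1 | intermediate
8 | methyl (2R)-5-hydroxy-2-(hydroxymethyl)-2,7-dimethyl-8-(3-methylbut-2-en-1-yl)-3,4-dihydro-2H-chromene-6-carboxylate | OC[C@@]1(C)CCc2c(O)c(C(=O)OC)c(C)c(CC=C(C)C)c2O1 | intermediate
9 | methyl (2R)-2-formyl-5-hydroxy-2,7-dimethyl-8-(3-methylbut-2-en-1-yl)-3,4-dihydro-2H-chromene-6-carboxylate | O=C[C@@]1(C)CCc2c(O)c(C(=O)OC)c(C)c(CC=C(C)C)c2O1 | intermediate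
10 | methyl (2R)-5-hydroxy-2,7-dimethyl-2-[(1E)-4-methylpenta-1,3-dien-1-yl]-8-(3-methylbut-2-en-1-yl)-3,4-dihydro-2H-chromene-6-carboxylate | CC(C)=C/C=C/[C@@]1(C)CCc2c(O)c(C(=O)OC)c(C)c(CC=C(C)C)c2O1 | intermediate
11 | (2R)-5-hydroxy-2,7-dimethyl-2-[(1E)-4-methylpenta-1,3-dien-1-yl]-8-(3-methylbut-2-en-1-yl)-3,4-dihydro-2H-chromene-6-carboxylic acid | CC(C)=C/C=C/[C@@]1(C)CCc2c(O)c(C(=O)O)c(C)c(CC=C(C)C)c2O1 | target

Total step count: 8. Longest linear sequence: 8 steps (1 to 11).

Steps most likely to fail

Step 2. The iodophenoxide is a good leaving group, so the tertiary ether may re-ionise on palladium. Enantiomeric purity would then erode, and the material could drift to the primary allyl terminus. Facial selectivity with a methyl-substituted allyl unit may also be modest. The fallback replaces asymmetric catalysis by enzymatic kinetic resolution.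
- It sets out from 2 and 3, which are joined with the same palladium source and the racemic ligand at short contact time to give racemic methyl 2-hydroxy-4-[(1-hydroxy-2-methylbut-3-en-2-yl)oxy]-3-iodo-6-methylbenzoate F1.
- Burkholderia cepacia lipase and vinyl acetate in MTBE are expected to acetylate the S enantiomer to methyl 4-{[(2S)-1-acetoxy-2-methylbut-3-en-2-yl]oxy}-2-hydroxy-3-iodo-6-methylbenzoate F2, which is removed by chromatography.
- The unreacted R alcohol is compound 4, where the route is rejoined.

Step 3. Several processes could compete with ring closure: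
- loss of iodine by reduction
- β-hydride elimination from the alkylpalladium species
- capture of arylpalladium by the neighbouring primary alkoxide
- 1,3-elimination of the activated borate with expulsion of the aryloxide

The fallback reverses the polarity at C4 and closes the same bond from two electrophiles. It sets out from 4.
- TBSCl and imidazole give methyl 4-{[(2R)-1-(tert-butyldimethylsilyloxy)-2-methylbut-3-en-2-yl]oxy}-2-hydroxy-3-iodo-6-methylbenzoate F3.
- 9-BBN-H gives the B-alkyl-9-BBN adduct of the silyl ether F4.
- NaBO3·4H2O oxidises it to methyl 4-{[(2R)-1-(tert-butyldimethylsilyloxy)-4-hydroxy-2-methylbutan-2-yl]oxy}-2-hydroxy-3-iodo-6-methylbenzoate F5.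
- Appel-type iodination (I2, PPh3, imidazole) gives methyl 4-{[(2R)-1-(tert-butyldimethylsilyloxy)-4-iodo-2-methylbutan-2-yl]oxy}-2-hydroxy-3-iodo-6-methylbenzoate F6.
- Nickel-catalysed reductive cross-electrophile coupling (NiCl2(dme), 4,4'-di-tert-butyl-2,2'-bipyridine, Zn, DMA) closes the ring to methyl (2R)-2-[(tert-butyldimethylsilyloxy)methyl]-5-hydroxy-2,7-dimethyl-3,4-dihydro-2H-chromene-6-carboxylate F7.
- TBAF returns the route to compound 6.

Step 5. Oxidative addition at the fully substituted, electron-rich ring may be slow. Reduction of the C–I bond or transposition of the allyl unit could then take over. The fallback delivers the prenyl group by sigmatropic rearrangement instead of cross-coupling and skips the iodide.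
- It sets out from 6, whose C5 phenol is alkylated (prenyl bromide, K2CO3, DMF, 50 °C) to methyl (2R)-2-(hydroxymethyl)-2,7-dimethyl-5-[(3-methylbut-2-en-1-yl)oxy]-3,4-dihydro-2H-chromene-6-carboxylate F8.
- Heating in N,N-diethylaniline at about 190 °C should trigger the para-Claisen sequence. Both ortho carbons are blocked, so the Claisen shift is followed by a Cope shift to C8 and rearomatisation.
- The two allyl inversions restore the linear prenyl group, and the route is rejoined at compound 8.

Further compounds
F1 | step 2 | racemic methyl 2-hydroxy-4-[(1-hydroxy-2-methylbut-3-en-2-yl)oxy]-3-iodo-6-methylbenzoate | OCC(C)(Oc1cc(C)c(C(=O)OC)c(O)c1I)C=C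
F2 | step 2 | methyl 4-{[(2S)-1-acetoxy-2-methylbut-3-en-2-yl]oxy}-2-hydroxy-3-iodo-6-methylbenzoate | CC(=O)OC[C@](Oc1cc(C)c(C(=O)OC)c(O)c1I)(C)C=C
F3 | step 3 | methyl 4-{[(2R)-1-(tert-butyldimethylsilyloxy)-2-methylbut-3-en-2-yl]oxy}-2-hydroxy-3-iodo-6-methylbenzoate | CC(C)(C)[Si](C)(C)OC[C@@](Oc1cc(C)c(C(=O)OC)c(O)c1I)(C)C=C
F4 | step 3 | B-alkyl-9-BBN adduct of the silyl ether | CC(C)(C)[Si](C)(C)OC[C@@](Oc1cc(C)c(C(=O)OC)c(O)c1I)(C)CCB1C2CCCC1CCC2
F5 | step 3 | methyl 4-{[(2R)-1-(tert-butyldimethylsilyloxy)-4-hydroxy-2-methylbutan-2-yl]oxy}-2-hydroxy-3-iodo-6-methylbenzoate | CC(C)(C)[Si](C)(C)OC[C@@](Oc1cc(C)c(C(=O)OC)c(O)c1I)(C)CCO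
F6 | step 3 | methyl 4-{[(2R)-1-(tert-butyldimethylsilyloxy)-4-iodo-2-methylbutan-2-yl]oxy}-2-hydroxy-3-iodo-6-methylbenzoate | CC(C)(C)[Si](C)(C)OC[C@@](Oc1cc(C)c(C(=O)OC)c(O)c1I)(C)CCI
F7 | step 3 | methyl (2R)-2-[(tert-butyldimethylsilyloxy)methyl]-5-hydroxy-2,7-dimethyl-3,4-dihydro-2H-chromene-6-carboxylate | CC(C)(C)[Si](C)(C)OC[C@@]1(C)CCc2c(O)c(C(=O)OC)c(C)cc2O1
F8 | step 5 | methyl (2R)-2-(hydroxymethyl)-2,7-dimethyl-5-[(3-methylbut-2-en-1-yl)oxy]-3,4-dihydro-2H-chromene-6-carboxylate | OC[C@@]1(C)CCc2c(OCC=C(C)C)c(C(=O)OC)c(C)cc2O1
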